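## Retrosynthetic overview

1. The lactone C3–O bond is made last, by a 4 → 5 ring expansion of benzocyclobutenone 21 (bicyclo[4.2.0]octatrienone numbering) with one oxygen atom of H2O2; this step also sets C3.
2. 21 comes from a [2+2] of 3,5-dimethoxybenzyne (resorcinol → 3) with the ketene silyl acetal of enoate 17; 17 comes from cross-metathesis of spiroketal alkene 15 with methyl acrylate.
3. 15 comes from alkynediol 13 by catalyst-controlled spiroacetalization; 13 is assembled on doubly lithiated propyne from (R)-propylene oxide and epoxide 8, made from (R)-epichlorohydrin.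
4. Ring order: the two oxolane rings (step 5), the four-membered ring (step 7), the lactone (step 8); the benzene ring is bought.

Assumption: for the two chiral catalysts (steps 5 and 8), the enantiomer named is taken to be the one that gives the configuration drawn; if a test run shows the opposite sense, its mirror image is used.

## Route

Step 1
Reactants: 1 resorcinol
Product: 2 1,3-dimethoxybenzene
Conditions: MeI (2.5 equiv), K2CO3, acetone, reflux
Reagents that add atoms: iodomethane, CI
Why: Williamson ether synthesis (SN2 of both phenoxides on MeI); no stereocentre is involved.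

Step 2
Reactants: 2 1,3-dimethoxybenzene
Product: 3 1-bromo-2,4-dimethoxybenzene
Conditions: NBS (1.0 equiv), MeCN, 0 °C → rt
Reagents that add atoms: N-bromosuccinimide, O=C1CCC(=O)N1Br
Why: Electrophilic aromatic bromination goes para to one OMe and ortho to the other, which marks the carbon that will later carry the lactone carbonyl.

Step 3
Reactants: 4 6-bromohex-1-ene; 5 (R)-epichlorohydrin
Product: 8 (R)-2-(hept-6-en-1-yl)oxirane, via hex-5-en-1-ylmagnesium bromide 6 (not isolated), via chlorohydrin 7 (not isolated)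
Conditions: Mg, THF, rt; CuI (5 mol%), 5, −40 → 0 °C; H2O; then NaOH (2 M aq), Et2O, rt
Reagents that add atoms: none
Why: Grignard formation, copper-catalysed SN2 opening of the epoxide at its CH2 terminus and Williamson closure with loss of chloride never touch the stereocentre, so the R configuration of 5 is carried into 8 (future C2 of the spiroketal).

Step 4
Reactants: 9 propyne; 10 (R)-propylene oxide; 8 (R)-2-(hept-6-en-1-yl)oxirane
Product: 13 (2R,8R)-pentadec-14-en-5-yne-2,8-diol, via 1,3-dilithiopropyne 11 (not isolated), via dilithium hexynolate 12 (not isolated)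
Conditions: n-BuLi (2.0 equiv), TMEDA, Et2O/hexane, −78 → 0 °C; 10, −78 → 0 °C; then 8, THF/DMPU, 0 °C → rt; H2O
Reagents that add atoms: none
Why: Sequential SN2 epoxide openings on a propyne dianion linchpin: the more reactive propargylic carbanion opens 10 at CH2, then the acetylide opens 8 at CH2, so both carbinol centres (future C7 and C2 of the spiroketal) come unchanged from the two epoxides.

Step 5
Reactants: 13 (2R,8R)-pentadec-14-en-5-yne-2,8-diol
Product: 15 (2R,5S,7R)-2-(hept-6-en-1-yl)-7-methyl-1,6-dioxaspiro[4.4]nonane, via Z enol ether 14 (not isolated)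
Conditions: AuCl (2 mol%), K2CO3 (10 mol%), MeCN, rt; filtration through basic Al2O3; then C2-symmetric imidodiphosphoric acid built from two (S)-3,3'-bis(2,4,6-triethylphenyl)-BINOL units (2 mol%), t-BuOMe, 4 Å molecular sieves, −35 °C
Reagents that add atoms: none
Why: 5-exo-dig hydroalkoxylation of the alkyne by the C2 hydroxyl gives the exocyclic enol ether, and a confined chiral Brønsted acid then effects a kinetic asymmetric spiroacetalization (protonation to an oxocarbenium/chiral anion pair, attack by the C8 hydroxyl on the face chosen by the catalyst), which sets the S spiro centre that a [4.4] spiroketal does not favour thermodynamically.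

Step 6
Reactants: 15 (2R,5S,7R)-2-(hept-6-en-1-yl)-7-methyl-1,6-dioxaspiro[4.4]nonane; 16 methyl acrylate
Product: 17 methyl (2E)-8-[(2R,5S,7R)-7-methyl-1,6-dioxaspiro[4.4]nonan-2-yl]oct-2-enoate
Conditions: 16 (4 equiv), second-generation Hoveyda–Grubbs catalyst RuCl2(H2IMes)(=CH-C6H4-2-O-i-Pr) (3 mol%), CH2Cl2, 40 °C
Reagents that add atoms: none
Why: Olefin cross-metathesis of a terminal alkene with an electron-poor acrylate is selective for the E cross product and is driven by loss of ethene; the neutral conditions leave the spiroketal untouched.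

Step 7
Reactants: 17 methyl (2E)-8-[(2R,5S,7R)-7-methyl-1,6-dioxaspiro[4.4]nonan-2-yl]oct-2-enoate; 3 1-bromo-2,4-dimethoxybenzene
Product: 21 3,5-dimethoxy-8-{6-[(2R,5S,7R)-7-methyl-1,6-dioxaspiro[4.4]nonan-2-yl]hexyl}bicyclo[4.2.0]octa-1,3,5-trien-7-one (both C8 epimers), via ketene silyl acetal 18 (not isolated), via 3,5-dimethoxybenzyne 19 (not isolated), via silyl methyl acetal 20 (not isolated)
Conditions: Et3SiH (1.2 equiv), RhCl(PPh3)3 (1 mol%), toluene, 60 °C, then evaporate; 3 (2 equiv), lithium 2,2,6,6-tetramethylpiperidide (2.2 equiv, from the amine and n-BuLi), THF, −78 → −20 °C; then Bu4NF, AcOH, THF, 0 °C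
Reagents that add atoms: none
Why: Rhodium-catalysed 1,4-hydrosilylation gives the ketene silyl acetal, reversible metalation of 3 funnels through loss of LiBr to the aryne, and a stepwise aryne [2+2] cycloaddition follows in which the nucleophilic carbon adds to the aryne carbon remote from OMe and the aryl anion next to OMe closes on the acetal carbon, so the carbonyl ends up beside the OMe-bearing carbon after fluoride unmasking; C8 forms as both epimers, which the next step makes irrelevant.

Step 8
Reactants: 21 3,5-dimethoxy-8-{6-[(2R,5S,7R)-7-methyl-1,6-dioxaspiro[4.4]nonan-2-yl]hexyl}bicyclo[4.2.0]octa-1,3,5-trien-7-one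
Product: 23 (3R)-5,7-dimethoxy-3-{6-[(2R,5S,7R)-7-methyl-1,6-dioxaspiro[4.4]nonan-2-yl]hexyl}-2-benzofuran-1(3H)-one, via perhydrate 22 (not isolated)
Conditions: Cu(MeCN)4PF6 (10 mol%), (S,S)-2,2'-(propane-2,2-diyl)bis(4-tert-butyl-4,5-dihydrooxazole) (12 mol%), urea–hydrogen peroxide adduct (1.5 equiv, in portions), EtOAc/MeCN 9:1, −20 °C
Reagents that add atoms: hydrogen peroxide (as its urea adduct), OO
Why: Proposed new method: the strained ketone adds H2O2 to give perhydrate 22, monovalent copper cleaves its O–O bond to a gem-hydroxy alkoxy radical, and strain-driven β-scission breaks only the C7–C8 bond (secondary benzylic radical, never an aryl radical), leaving an ortho-carboxylate on divalent copper; the planar benzylic radical, common to both C8 epimers, is captured by the chiral copper carboxylate and C–O reductive elimination from trivalent copper closes the γ-lactone with the bisoxazoline choosing the face, so the ring grows from four to five atoms, the oxygen lands on the benzylic side whatever the migratory aptitude of the electron-rich aryl group, and C3 is set as R from an epimeric mixture; the closest known reaction types are the copper- or iron-induced β-fragmentation of cycloalkanone perhydrates to ω-carboxyalkyl radicals and copper/bisoxazoline-catalysed enantioselective radical C–O coupling of the Kharasch–Sosnovsky type, combined here as a radical, enantioconvergent counterpart of the Baeyer–Villiger ring expansion.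

## Compound list

1 | resorcinol | Oc1cccc(O)c1 | starting material
2 | 1,3-dimethoxybenzene | COc1cccc(OC)c1 | intermediate
3 | 1-bromo-2,4-dimethoxybenzene | COc1ccc(Br)c(OC)c1 | intermediate
4 | 6-bromohex-1-ene | C=CCCCCBr | starting material
5 | (R)-epichlorohydrin | ClC[C@H]1CO1 | starting material
6 | hex-5-en-1-ylmagnesium bromide | C=CCCCC[Mg]Br | intermediate
7 | (R)-1-chloronon-8-en-2-ol (chlorohydrin) | C=CCCCCC[C@@H](O)CCl | intermediate
8 | (R)-2-(hept-6-en-1-yl)oxirane | C=CCCCCC[C@@H]1CO1 | intermediate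
9 | propyne | CC#C | starting material
10 | (R)-propylene oxide | C[C@@H]1CO1 | starting material
11 | 1,3-dilithiopropyne | [Li]CC#C[Li] | intermediate
12 | dilithium salt of (R)-hex-5-yn-2-ol (dilithium hexynolate) | C[C@@H](O[Li])CCC#C[Li] | intermediate
13 | (2R,8R)-pentadec-14-en-5-yne-2,8-diol | C[C@@H](O)CCC#CC[C@H](O)CCCCCC=C | intermediate
14 | (3R,1Z)-1-[(5R)-5-methyloxolan-2-ylidene]dec-9-en-3-ol (Z enol ether) | C=CCCCCC[C@@H](O)C/C=C1/CC[C@@H](C)O1 | intermediate
15 | (2R,5S,7R)-2-(hept-6-en-1-yl)-7-methyl-1,6-dioxaspiro[4.4]nonane | C=CCCCCC[C@@H]1CC[C@]2(CC[C@@H](C)O2)O1 | intermediate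
16 | methyl acrylate | C=CC(=O)OC | starting material
17 | methyl (2E)-8-[(2R,5S,7R)-7-methyl-1,6-dioxaspiro[4.4]nonan-2-yl]oct-2-enoate | COC(=O)/C=C/CCCCC[C@@H]1CC[C@]2(CC[C@@H](C)O2)O1 | intermediate
18 | triethyl({1-methoxy-8-[(2R,5S,7R)-7-methyl-1,6-dioxaspiro[4.4]nonan-2-yl]oct-1-en-1-yl}oxy)silane (ketene silyl acetal, E/Z mixture) | COC(O[Si](CC)(CC)CC)=CCCCCCC[C@@H]1CC[C@]2(CC[C@@H](C)O2)O1 | intermediate
19 | 3,5-dimethoxybenzyne | COC1=CC#CC(OC)=C1 | intermediate
20 | 7-methoxy-7-(triethylsilyloxy) acetal of 21 (silyl methyl acetal, stereoisomer mixture) | COc1cc(OC)c2c(c1)C(CCCCCC[C@@H]1CC[C@]3(CC[C@@H](C)O3)O1)C2(OC)O[Si](CC)(CC)CC | intermediate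
21 | 3,5-dimethoxy-8-{6-[(2R,5S,7R)-7-methyl-1,6-dioxaspiro[4.4]nonan-2-yl]hexyl}bicyclo[4.2.0]octa-1,3,5-trien-7-one (both C8 epimers) | COc1cc(OC)c2c(c1)C(CCCCCC[C@@H]1CC[C@]3(CC[C@@H](C)O3)O1)C2=O | intermediate
22 | 7-hydroperoxy-7-hydroxy adduct of 21 (perhydrate) | COc1cc(OC)c2c(c1)C(CCCCCC[C@@H]1CC[C@]3(CC[C@@H](C)O3)O1)C2(O)OO | intermediate
23 | (3R)-5,7-dimethoxy-3-{6-[(2R,5S,7R)-7-methyl-1,6-dioxaspiro[4.4]nonan-2-yl]hexyl}-2-benzofuran-1(3H)-one | COc1cc(OC)c2c(c1)[C@@H](CCCCCC[C@@H]1CC[C@]3(CC[C@@H](C)O3)O1)OC2=O | target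

## Step count and risks

Total steps: 8. Longest linear sequence: 6 steps (3 → 4 → 5 → 6 → 7 → 8); steps 1 and 2 form the short arene branch that joins at step 7.

Three steps most likely to fail:

1. Step 8 (the proposed new ring expansion). Risks: a polar background Baeyer–Villiger reaction with aryl migration, outer-sphere oxidation of the benzylic radical that erodes the selectivity at C3, and copper-induced decomposition of H2O2. The fallback uses known chemistry, sets out from 21 and comes back to the route at 23. Ring opening of 21 with NaOMe in MeOH (the alkoxide adduct opens to the lateral dienolate of an ortho-alkyl benzoate) gives methyl 2,4-dimethoxy-6-{7-[(2R,5S,7R)-7-methyl-1,6-dioxaspiro[4.4]nonan-2-yl]heptyl}benzoate F1. Benzylic oxidation (Rh2(cap)4, t-BuOOH, NaHCO3, 1,2-dichloroethane, 40 °C; the ether C–H bonds of the spiroketal are the competing site) gives the aryl ketone methyl 2,4-dimethoxy-6-{7-[(2R,5S,7R)-7-methyl-1,6-dioxaspiro[4.4]nonan-2-yl]heptanoyl}benzoate F2. Asymmetric transfer hydrogenation with RuCl(p-cymene)[(R,R)-TsDPEN] and HCO2Na in H2O/CH2Cl2 gives methyl 2-{(1R)-1-hydroxy-7-[(2R,5S,7R)-7-methyl-1,6-dioxaspiro[4.4]nonan-2-yl]heptyl}-4,6-dimethoxybenzoate F3, which lactonises to 23 on work-up (K2CO3, MeOH if needed).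

2. Step 7 (aryne [2+2] with a functionalised ketene silyl acetal). Risks: metalation of 3 between the two OMe groups instead of next to Br, and attack of the amide base on 18. The fallback sets out from 15 (with 3) and comes back to the route at 21. Linear hydroformylation of 15 (Rh(acac)(CO)2, BIPHEPHOS, CO/H2, toluene, 60 °C) gives 8-[(2R,5S,7R)-7-methyl-1,6-dioxaspiro[4.4]nonan-2-yl]octanal F4. Me3SiCl, Et3N and NaI in MeCN give trimethyl({8-[(2R,5S,7R)-7-methyl-1,6-dioxaspiro[4.4]nonan-2-yl]oct-1-en-1-yl}oxy)silane F5. MeLi in THF releases the lithium enolate of the aldehyde F6, which is added at −78 °C to 3 and lithium 2,2,6,6-tetramethylpiperidide. The known aryne–aldehyde enolate [2+2], with the same regiochemistry as in step 7, gives 3,5-dimethoxy-8-{6-[(2R,5S,7R)-7-methyl-1,6-dioxaspiro[4.4]nonan-2-yl]hexyl}bicyclo[4.2.0]octa-1,3,5-trien-7-ol F7, and Dess–Martin periodinane with NaHCO3 in CH2Cl2 oxidises it to 21.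

3. Step 5 (catalyst-controlled spiroacetalization). Risks: the catalyst has to override two resident stereocentres, and gold may close the second ring early and without selectivity. The fallback sets out from 13 and comes back to the route at 15. Thermodynamic cycloisomerisation (AuCl3, 2 mol%, MeOH, rt) followed by equilibration with camphorsulfonic acid in CH2Cl2 gives 15 together with about an equal amount of its spiro epimer (2R,5R,7R)-2-(hept-6-en-1-yl)-7-methyl-1,6-dioxaspiro[4.4]nonane F8. The two are separated by chromatography (preparative HPLC if needed), and F8 is recycled by renewed acid equilibration.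

Further compounds
F1 | step 8 | methyl 2,4-dimethoxy-6-{7-[(2R,5S,7R)-7-methyl-1,6-dioxaspiro[4.4]nonan-2-yl]heptyl}benzoate | COC(=O)c1c(OC)cc(OC)cc1CCCCCCC[C@@H]1CC[C@]2(CC[C@@H](C)O2)O1
F2 | step 8 | methyl 2,4-dimethoxy-6-{7-[(2R,5S,7R)-7-methyl-1,6-dioxaspiro[4.4]nonan-2-yl]heptanoyl}benzoate | COC(=O)c1c(OC)cc(OC)cc1C(=O)CCCCCC[C@@H]1CC[C@]2(CC[C@@H](C)O2)O1
F3 | step 8 | methyl 2-{(1R)-1-hydroxy-7-[(2R,5S,7R)-7-methyl-1,6-dioxaspiro[4.4]nonan-2-yl]heptyl}-4,6-dimethoxybenzoate | COC(=O)c1c(OC)cc(OC)cc1[C@H](O)CCCCCC[C@@H]1CC[C@]2(CC[C@@H](C)O2)O1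
F4 | step 7 | 8-[(2R,5S,7R)-7-methyl-1,6-dioxaspiro[4.4]nonan-2-yl]octanal | O=CCCCCCCC[C@@H]1CC[C@]2(CC[C@@H](C)O2)O1
F5 | step 7 | trimethyl({8-[(2R,5S,7R)-7-methyl-1,6-dioxaspiro[4.4]nonan-2-yl]oct-1-en-1-yl}oxy)silane | C[Si](C)(C)OC=CCCCCCC[C@@H]1CC[C@]2(CC[C@@H](C)O2)O1
F6 | step 7 | lithium 8-[(2R,5S,7R)-7-methyl-1,6-dioxaspiro[4.4]nonan-2-yl]oct-1-en-1-olate | [Li]OC=CCCCCCC[C@@H]1CC[C@]2(CC[C@@H](C)O2)O1
F7 | step 7 | 3,5-dimethoxy-8-{6-[(2R,5S,7R)-7-methyl-1,6-dioxaspiro[4.4]nonan-2-yl]hexyl}bicyclo[4.2.0]octa-1,3,5-trien-7-ol | COc1cc(OC)c2c(c1)C(CCCCCC[C@@H]1CC[C@]3(CC[C@@H](C)O3)O1)C2O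
F8 | step 5 | (2R,5R,7R)-2-(hept-6-en-1-yl)-7-methyl-1,6-dioxaspiro[4.4]nonane | C=CCCCCC[C@@H]1CC[C@@]2(CC[C@@H](C)O2)O1
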